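(All runs are simulated with made-up constants; noise was put on by code.)

Late in the run, at 30 h, two chemists disagree on how much substrate of either hand is still in the flask.

| setting | south-east | south-west | flask |
|---|---|---|---|
| left-handed substrate | 0.20 M | 0.20 M | 0.20 M |
| right-handed substrate | 0.20 M | 0.20 M | 0.20 M |
| reagent | 0.40 M | 0.40 M | 0.400 M |
| racemization catalyst | 14 mM | 22 mM | 10 mM |
| remark | run made earlier | run made earlier |  |
| time |  |  | 30 h |

| run | time / h | left-handed substrate / % | right-handed substrate / % |
|---|---|---|---|
| south-east | 5.00 | 27.3 | 27.7 |
| south-east | 10.0 | 18.7 | 19.6 |
| south-east | 15.0 | 15.5 | 16.5 |
| south-east | 20.0 | 14.9 | 12.0 |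
| south-west | 1.33 | 40.0 | 41.1 |
| south-west | 3.00 | 32.4 | 34.7 |
| south-west | 8.00 | 24.7 | 23.8 |
| south-west | 20.0 | 11.2 | 13.4 |

(standard deviation of a reading: 1 percentage point)

* part of the left-handed substrate and right-handed substrate charged together that has reacted at 30 h
* excess of left-handed product over right-handed product in the product at 30 h
* excess of right-handed substrate over left-handed substrate among what is left of the two at 30 h

- reagent is single-handed; left-handed substrate and right-handed substrate are mirror images of each other, charged as a racemate, each of them at the stated concentration
- an excess is the difference of the two amounts in percent of their sum
- an excess is below zero if the other one leads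
- the handed part of reagent does not stay in what it makes, so the products of the two hands are mirror images too

Both start from the last readings at 20.0 h. Left-handed substrate leads by 2.9 percentage points in the south-east run and right-handed substrate by 2.2 points in the south-west run, with a scatter of 1 point per reading. Since the lead changes sides, both chemists count the hands together, and the mean share left over the two runs is 25.8 %.

The first chemist treats the loss as pseudo-first-order, so equal stretches of hours remove equal fractions. The flask's time is 1.50 times that of the readings, which gives 86.9 % reacted.

The second chemist, whose reckoning I adopt, looks at the charge. Reagent at 0.40 M stands level with the two hands together, and each reaction uses one of each, so [reagent] should fall with the substrate and the reciprocal of the share left should climb in a straight line. The slope of that line, divided by the reagent charge, is the pool constant 0.360 L mol⁻¹ h⁻¹: the second-order rate constant for reagent meeting substrate of either hand. For the flask it gives 81.2 % reacted. This assumes the flask's catalyst, lower than in either run, still keeps the hands level. I leave the product excess open, since the readings show substrates alone.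

The forecast says 81 %, 50 % and 1 %, and calls its product excess “a guess with a very wide range”.

The flask gives 80.6 % reacted, 42.2 % and 0.812 %, so the second chemist's count stands against the first chemist's 86.9 %. At 30.0 h the flask keeps 15 % of its reagent charge. At 3.00 h, with 66.7 % of the reagent still there, a first-order law on the start constant 0.144 h⁻¹ gives 35.1 % reacted, the pool constant's line gives 30.2 %, and the flask stands at 31.6 %, so at that time too the first-order figure lies further from the flask than the line does.

    2 racemization catalyst ⇌ resting dimer, settled at all times (K = 140 L mol⁻¹)
    2 reagent → self-condensation product (k = 0.0110 L mol⁻¹ h⁻¹)
    reagent + left-handed substrate → left-handed product (k = 0.570 L mol⁻¹ h⁻¹)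
    reagent + right-handed substrate → right-handed product (k = 0.220 L mol⁻¹ h⁻¹)
    left-handed substrate + racemization catalyst ⇌ right-handed substrate + racemization catalyst, rate k5*[racemization catalyst]*[left-handed substrate] forward; the back reaction follows from the equilibrium constant (k = 150 L mol⁻¹ h⁻¹)

A neighbour flask charged with 0.24 M of reagent starts 0.160 M short of the substrate, so the straight line gives way to the ratio [substrate]/[reagent], which the pool constant multiplies by 5.63 over 30 h. That ratio reaches 9.40, which means 55.2 % reacted; the simulation gives 55.0 %.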